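5 questions stand on 4 flasks of one recipe: which flask holds the most target after 2.5 min, and how much target each holds.

| flask | substrate | partner | other conformer | temperature | remark | time |
|---|---|---|---|---|---|---|
| alder | 0.18 M | 4 equiv | 0.25 equiv | 20 °C | run made earlier |  |
| winter | 0.091 M | 4.00 equiv | 0.250 equiv |  | at −5 °C until 30 s, from then on at 45 °C | 2.5 min |
| midnight | 0.091 M | 4.00 equiv | 0.250 equiv | 20 °C |  | 2.5 min |
| summer | 0.091 M | 4.00 equiv | 0.250 equiv | 45 °C |  | 2.5 min |
| dusk | 0.091 M | 4.00 equiv | 0.250 equiv | −5 °C |  | 2.5 min |

alder run (percent of the substrate and other conformer together charged)

| time / s | target / % |
|---|---|
| 10.0 | 13.2 |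
| 15.0 | 17.7 |
| 20.0 | 22.2 |
| 30.0 | 29.0 |

(standard deviation of a reading: 0.5 percentage points)

- steps that have been proposed: partner -> decomposed reagent; other conformer -> decomposition product; substrate + partner -> target; substrate <-> other conformer; partner + other conformer -> isomer of the product
- in a conversion other conformer counts as not yet reacted
- the earlier runs do not show what temperature does; that part of a forecast is a guess

1. the flask with the highest amount of target, in percent of the substrate and other conformer together charged ("all alike" if they lie within 1.5 percentage points) (winter / midnight / summer / dusk / all alike)
2. final target, as a percentage of the substrate and other conformer together charged, in winter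
3. final target, as a percentage of the substrate and other conformer together charged, in midnight
4. final target, as a percentage of the substrate and other conformer together charged, in summer
5. final target, as a percentage of the substrate and other conformer together charged, in dusk

I read the alder run at 20 °C and build the flask one step at a time. I count substrate and other conformer as one pool, which the proposed exchange substrate ⇌ other conformer allows, and write L for the logarithm of pool charged over pool unreacted. First I take the main step, substrate + partner → target, with the partner in excess: this is pseudo-first-order with constant κ, proportional to the partner concentration, so L should grow in a straight line. It does not: L is 0.142 at 10.0 s, and the line would give 0.426 at 30.0 s, but the reading gives less, 0.342. By that reading the main step has used 9.06% of the partner in the alder run.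

So I add partner → decomposed reagent, first order with constant λ, and at time t L becomes R(1 − e^(−λt)), with R = κ/λ. The two readings give λ = 0.0233 s⁻¹ and R = 0.681, both rough, since each reading carries 0.5 percentage points. R is what I call the reach: the total L that a partner charge can buy before it has decayed. In this reckoning, for a fixed course of temperature, it goes with the partner concentration.

Midnight has about half the alder concentration, so with the main step by itself κ = 0.00802 s⁻¹ gives 70.0% target. With the decay added, the reach in midnight is 0.344, and the partner's lifetime as read from the alder run, 42.9 s, is shorter than 2.5 min, so L nearly reaches it and I get 28.4%. The steps partner + other conformer → isomer of the product and other conformer → decomposition product leave no mark I can size in the target readings, but both take material away, so I expect my number to err high rather than low. The alder run has one temperature, so I give the other flasks no number.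

The forecast has midnight highest, with 42% in winter, 47% in midnight, 40% in summer and 16% in dusk, and says “Midnight is narrowly favoured, with low confidence”. For midnight my 28.4% stands lower than its 47%.

The flasks give 12.4% in winter, 27.7% in midnight, 9.48% in summer and 16.6% in dusk, so midnight holds the most.

    partner → decomposed reagent (k = 0.0220 s⁻¹, Ea = 87.0 kJ mol⁻¹)
    other conformer → decomposition product (k = 6.20 × 10⁻⁵ s⁻¹, Ea = 93.0 kJ mol⁻¹)
    substrate + partner → target (k = 0.0230 M⁻¹ s⁻¹, Ea = 47.0 kJ mol⁻¹)
    substrate ⇌ other conformer (K = 0.0110, k = 0.0200 s⁻¹, Ea = 71.0 kJ mol⁻¹, ΔH = −11.0 kJ mol⁻¹)
    partner + other conformer → isomer of the product (k = 0.130 M⁻¹ s⁻¹, Ea = 65.0 kJ mol⁻¹)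
    (constants at 20 °C)

In midnight the partner's half-life by its decay, 31.5 s, is shorter than the substrate's half-life by the main step at the charged partner, 82.8 s, and the target there gives L = 0.324, against my reach of 0.344. Winter's target, with 0% of the partner left, gives L = 0.133, which I take as the reach of that course of temperature; a quarter of that, for the neighbour of winter charged with 1.00 equiv of partner, gives 3.26%, and that neighbour holds 3.29%.

The earlier runs and the new flask stem from a simulated flask with constants of no real substance; the scatter is artificial.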